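**Retrosynthetic overview**

1. The C11=C12 bond is cut (Wittig) into a C15 phosphonium salt that carries the 3,5,6-triol ring and a C25 ε-apo-aldehyde; the latter comes from the ε-C15 phosphonium salt (from (R)-α-ionone) and the C10 dialdehyde.
2. The C15 salt comes from a C13 trihydroxy enone (vinyl Grignard, then PPh3·HBr); its C7=C8 bond is made by Wittig olefination of a bridged lactol.
3. Enabling feature: in the trihydroxy ring the oxygen on C3 and the side-chain carbon C7 on C6 are cis and 1,4 to each other, so they can be tied as a lactone O–C7(=O). The ring then is the carbocycle of a 2-oxabicyclo[2.2.2]octene, the [4+2] adduct of 3-(benzyloxy)-4-methyl-2-pyranone (C3–C4–C5–C6, ring O, C7) and 2-methylpropene (C1, C2), in which C1–C6 and C2–C3 form together.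
4. The lactone bridge is not in the target: it fixes C3 relative to C6, steers the hydration at C5 to its own face, and is then reduced and opened to the 3-OH and the C7 aldehyde.
5. Ring order: pyranone (acid cyclodehydration), then cyclohexene plus lactone bridge in the cycloaddition, then bridge opened; the ε ring is bought with C6' in place and C3' is set by CBS reduction.

Key step: step 3

Assumption: the enantiopure natural-grade ketone of the ε half and the C10 dialdehyde are purchased; the facial sense of the ligand in step 3 is assigned by analogy only, and the antipodal ligand, also commercial, is used if the adduct proves to be the mirror image.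

**Trihydroxy half**

Step 1
Reactants: 1 methyl 2-(benzyloxy)acetate; 2 4,4-dimethoxybutan-2-one
Product: 4 methyl 2-(benzyloxy)-3-hydroxy-5,5-dimethoxy-3-methylpentanoate (diastereomer mixture), via lithium enolate 3 (not isolated)
Conditions: LiN(iPr)2 (1.1 equiv), THF, −78 °C, 1 then 2; aq. NH4Cl
Reagents that add atoms: none
Why: Aldol addition: the lithium enolate of the α-benzyloxy ester should add to the methyl ketone at −78 °C faster than it deprotonates it, and the two new stereocentres need no control because both become sp2 carbons in step 2.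

Step 2
Reactants: 4 methyl 2-(benzyloxy)-3-hydroxy-5,5-dimethoxy-3-methylpentanoate
Product: 6 3-(benzyloxy)-4-methyl-2H-pyran-2-one, via 6-methoxy-5,6-dihydropyranone 5 (not isolated)
Conditions: TsOH·H2O (0.3 equiv), toluene, 110 °C, MeOH distilled off
Reagents that add atoms: none
Why: Acid-mediated cyclodehydration to a 2-pyranone: the acetal ionises, the ester carbonyl closes the six-membered lactone, and loss of water and methanol is driven by formation of the conjugated pyranone, a standard entry to 4-methyl-2-pyranones that should leave the benzyl ether untouched.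

Step 3
Reactants: 6 3-(benzyloxy)-4-methyl-2H-pyran-2-one; 7 2-methylpropene
Product: 8 (1S,4S)-4-(benzyloxy)-5,8,8-trimethyl-2-oxabicyclo[2.2.2]oct-5-en-3-one
Conditions: [Cu((S,S)-tBu-box)](SbF6)2 (10 mol %), 7 (10 equiv, condensed), 4 Å MS, CH2Cl2, sealed tube, −20 → 25 °C
Reagents that add atoms: none
Why: Proposed new method: the dicationic divalent copper centre should bind the lactone carbonyl oxygen and the 3-benzyloxy oxygen of 6 as a five-membered chelate and lower the LUMO of the pyranone, which then takes up 2-methylpropene as an inverse-electron-demand diene in a concerted but asynchronous [4+2], the CH2 terminus of the alkene bonding first to C6 of the pyranone (the later C3 carbinol carbon) and the developing tertiary cation collapsing on C3 of the pyranone (the later C6 carbinol carbon). The closest known reaction type is the bis(oxazoline)–copper-catalysed inverse-demand Diels–Alder reaction of 3-carboalkoxy-2-pyranones with enol ethers and indenes, together with carbonyl–ene reactions of glyoxylates under the same catalysts in which 2-methylpropene itself is the nucleophile. Two rings close at once: the cyclohexene by [4+2] cycloaddition, suprafacial on both partners, and with it the lactone becomes the two-atom bridge of the 2-oxabicyclo[2.2.2]octene. Both new stereocentres are bridgeheads of this bicycle, so their relative configuration (ring oxygen cis to the carbonyl carbon, that is the later 3-OH cis to C7) is fixed by topology, the symmetric alkene raising no endo/exo question, and their absolute configuration is to be set by the tert-butyl groups of the ligand, which close one face of the planar chelate. Regioselectivity is needed and follows from polarity (nucleophilic CH2 to the vinylogous acyl terminus, cationic CMe2 to the enolate-like carbon); chemoselectivity over cationic oligomerisation of the alkene, ene-type proton loss and retro-[4+2] loss of CO2 is sought through a non-protic chelating Lewis acid with SbF6 counter-ions, molecular sieves and a temperature not above 25 °C.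

Step 4
Reactants: 8 (1S,4S)-4-(benzyloxy)-5,8,8-trimethyl-2-oxabicyclo[2.2.2]oct-5-en-3-one
Product: 9 (1S,4S,5S)-4-(benzyloxy)-5-hydroxy-5,8,8-trimethyl-2-oxabicyclo[2.2.2]octan-3-one
Conditions: Mn(dpm)3 (10 mol %), PhSiH3 (2 equiv), O2 (1 atm), iPrOH/CH2Cl2, 0 °C → rt
Reagents that add atoms: dioxygen O=O
Why: Mukaiyama hydration (hydrogen-atom transfer): hydrogen should add to the CH end of the trisubstituted alkene, and the tertiary C5 radical should take up oxygen on the face syn to the lactone bridge, because the other face is screened by the syn methyl group of the CMe2 bridge, which sets C5 with its hydroxyl cis to the ring oxygen.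

Step 5
Reactants: 9 (1S,4S,5S)-4-(benzyloxy)-5-hydroxy-5,8,8-trimethyl-2-oxabicyclo[2.2.2]octan-3-one
Product: 10 (1S,4S,5S)-4,5-dihydroxy-5,8,8-trimethyl-2-oxabicyclo[2.2.2]octan-3-one
Conditions: H2 (1 atm), Pd/C (10 %), EtOAc, rt
Reagents that add atoms: none
Why: Hydrogenolysis of the benzyl ether; the molecule has no alkene at this stage and no stereocentre is touched.

Step 6
Reactants: 10 (1S,4S,5S)-4,5-dihydroxy-5,8,8-trimethyl-2-oxabicyclo[2.2.2]octan-3-one
Product: 11 (1S,4S,5S)-5,8,8-trimethyl-2-oxabicyclo[2.2.2]octane-3,4,5-triol (lactol, 3-epimer mixture)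
Conditions: iBu2AlH (3.5 equiv), CH2Cl2, −78 °C; aq. Rochelle salt
Reagents that add atoms: none
Why: Partial reduction of a lactone: at −78 °C the aluminium hemiacetal of the bridged lactol should persist and collapse to the lactol only on work-up, the extra hydride being consumed by the two tertiary hydroxyls.

Step 7
Reactants: 11 (1S,4S,5S)-5,8,8-trimethyl-2-oxabicyclo[2.2.2]octane-3,4,5-triol; 12 1-(triphenylphosphoranylidene)propan-2-one
Product: 13 (E)-4-[(1S,2S,4S)-1,2,4-trihydroxy-2,6,6-trimethylcyclohexyl]but-3-en-2-one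
Conditions: 12 (2.5 equiv), toluene, 90 °C
Reagents that add atoms: none
Why: Wittig reaction of a lactol: the bridged lactol is in equilibrium with the cis-4-hydroxy aldehyde, which the ketone-stabilised ylide should trap under neutral conditions to give the E-enone (thermodynamic selectivity of stabilised ylides), opening the temporary bridge to the free 3-OH and the C7=C8 bond.

Step 8
Reactants: 13 (E)-4-[(1S,2S,4S)-1,2,4-trihydroxy-2,6,6-trimethylcyclohexyl]but-3-en-2-one; 14 vinylmagnesium bromide
Product: 15 (1E)-3-methyl-1-[(1S,2S,4S)-1,2,4-trihydroxy-2,6,6-trimethylcyclohexyl]penta-1,4-dien-3-ol (3-epimer mixture)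
Conditions: 14 (5 equiv), THF, −40 → 0 °C; aq. NH4Cl
Reagents that add atoms: none
Why: Grignard 1,2-addition to the enone, as in the conversion of ionones into vinyl carbinols; the new carbinol centre is not controlled and is lost in step 9.

Step 9
Reactants: 15 (1E)-3-methyl-1-[(1S,2S,4S)-1,2,4-trihydroxy-2,6,6-trimethylcyclohexyl]penta-1,4-dien-3-ol
Product: 16 [(2E,4E)-3-methyl-5-[(1S,2S,4S)-1,2,4-trihydroxy-2,6,6-trimethylcyclohexyl]penta-2,4-dien-1-yl]triphenylphosphonium bromide
Conditions: PPh3·HBr (1.1 equiv), MeOH, 20 °C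
Reagents that add atoms: triphenylphosphine hydrobromide [PH+](c1ccccc1)(c1ccccc1)c1ccccc1.[Br-]
Why: SN1-type allylic transposition, the standard route from vinyl carbinols to C15 phosphonium salts: the doubly allylic tertiary carbinol should ionise far more readily than the 6-hydroxyl (β to the 5-hydroxyl and without such stabilisation), and triphenylphosphine captures the dienyl cation at its primary terminus to give mainly the 9E salt.

**ε half**

Step 10
Reactants: 17 (R)-α-ionone, (E)-4-[(1R)-2,6,6-trimethylcyclohex-2-en-1-yl]but-3-en-2-one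
Product: 18 2-methyl-2-[(E)-2-[(1R)-2,6,6-trimethylcyclohex-2-en-1-yl]ethenyl]-1,3-dioxolane
Conditions: (Me3SiOCH2)2 (1.5 equiv), Me3SiOTf (2 mol %), CH2Cl2, −78 → −20 °C; pyridine
Reagents that add atoms: 1,2-bis(trimethylsilyloxy)ethane C[Si](C)(C)OCCO[Si](C)(C)C
Why: Ketalisation with the bis(silyl) ether of ethylene glycol under silyl triflate catalysis at low temperature, which protects enones without moving the double bond and so should preserve the C6 stereocentre.

Step 11
Reactants: 18 2-methyl-2-[(E)-2-[(1R)-2,6,6-trimethylcyclohex-2-en-1-yl]ethenyl]-1,3-dioxolane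
Product: 19 (4R)-3,5,5-trimethyl-4-[(E)-2-(2-methyl-1,3-dioxolan-2-yl)ethenyl]cyclohex-2-en-1-one
Conditions: Rh2(cap)4 (1 mol %), tBuOOH (70 % aq., 5 equiv), K2CO3 (0.5 equiv), CH2Cl2, rt
Reagents that add atoms: tert-butyl hydroperoxide CC(C)(C)OO
Why: Allylic C–H oxidation with tert-butyl hydroperoxide (peroxyl radical chain) should take place at the ring CH2 next to the trisubstituted alkene, the only unhindered allylic methylene; the existing stereocentre, γ to the new ketone, should not be epimerised by the weak base.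

Step 12
Reactants: 19 (4R)-3,5,5-trimethyl-4-[(E)-2-(2-methyl-1,3-dioxolan-2-yl)ethenyl]cyclohex-2-en-1-one
Product: 20 (1R,4R)-3,5,5-trimethyl-4-[(E)-2-(2-methyl-1,3-dioxolan-2-yl)ethenyl]cyclohex-2-en-1-ol
Conditions: (S)-2-methyl-CBS-oxazaborolidine (20 mol %), catecholborane (1.5 equiv), toluene, −78 °C
Reagents that add atoms: none
Why: Corey–Bakshi–Shibata reduction: the catalyst differentiates the alkenyl and CH2 flanks of the cyclohexenone, and the (S)-catalyst should deliver hydride to give the 3R carbinol, trans to the side chain, by reagent control, while the ketal masks the other ketone.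

Step 13
Reactants: 20 (1R,4R)-3,5,5-trimethyl-4-[(E)-2-(2-methyl-1,3-dioxolan-2-yl)ethenyl]cyclohex-2-en-1-ol
Product: 21 (E)-4-[(1R,4R)-4-hydroxy-2,6,6-trimethylcyclohex-2-en-1-yl]but-3-en-2-one
Conditions: 0.1 M aq. HCl, THF, 0 °C
Reagents that add atoms: water O
Why: Mild acid hydrolysis of the allylic ketal (fast, through an allyl-stabilised oxocarbenium ion) at 0 °C, conditions under which the ring allylic alcohol should not ionise.

Step 14
Reactants: 21 (E)-4-[(1R,4R)-4-hydroxy-2,6,6-trimethylcyclohex-2-en-1-yl]but-3-en-2-one; 14 vinylmagnesium bromide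
Product: 22 (1R,4R)-4-[(1E)-3-hydroxy-3-methylpenta-1,4-dien-1-yl]-3,5,5-trimethylcyclohex-2-en-1-ol (side-chain epimer mixture)
Conditions: 14 (3.5 equiv), THF, −20 → 0 °C; aq. NH4Cl
Reagents that add atoms: none
Why: Grignard 1,2-addition to the methyl ketone; excess reagent covers the free hydroxyl, and the new centre is lost in step 15.

Step 15
Reactants: 22 (1R,4R)-4-[(1E)-3-hydroxy-3-methylpenta-1,4-dien-1-yl]-3,5,5-trimethylcyclohex-2-en-1-ol
Product: 23 [(2E,4E)-5-[(1R,4R)-4-hydroxy-2,6,6-trimethylcyclohex-2-en-1-yl]-3-methylpenta-2,4-dien-1-yl]triphenylphosphonium bromide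
Conditions: PPh3·HBr (1.05 equiv), MeOH, 20 °C
Reagents that add atoms: triphenylphosphine hydrobromide [PH+](c1ccccc1)(c1ccccc1)c1ccccc1.[Br-]
Why: SN1-type allylic transposition: the tertiary doubly allylic carbinol should ionise much faster than the secondary ring allylic alcohol, and the cation is captured by the phosphine at its primary terminus.

Step 16
Reactants: 23 [(2E,4E)-5-[(1R,4R)-4-hydroxy-2,6,6-trimethylcyclohex-2-en-1-yl]-3-methylpenta-2,4-dien-1-yl]triphenylphosphonium bromide; 24 (2E,4E,6E)-2,7-dimethylocta-2,4,6-trienedial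
Product: 26 (2E,4E,6E,8E,10E,12E)-13-[(1R,4R)-4-hydroxy-2,6,6-trimethylcyclohex-2-en-1-yl]-2,7,11-trimethyltrideca-2,4,6,8,10,12-hexaenal, via phosphorus ylide 25 (not isolated)
Conditions: NaOMe (1.1 equiv), MeOH/CH2Cl2, 24 (2 equiv), −10 °C → rt; then heptane, 90 °C
Reagents that add atoms: none
Why: Wittig reaction: the semi-stabilised ylide should condense once with the symmetric dialdehyde used in excess, the C25 aldehyde being a poorer electrophile than the dialdehyde, and Z isomers are equilibrated thermally to the all-E polyene.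

**Coupling**

Step 17
Reactants: 16 [(2E,4E)-3-methyl-5-[(1S,2S,4S)-1,2,4-trihydroxy-2,6,6-trimethylcyclohexyl]penta-2,4-dien-1-yl]triphenylphosphonium bromide; 26 (2E,4E,6E,8E,10E,12E)-13-[(1R,4R)-4-hydroxy-2,6,6-trimethylcyclohex-2-en-1-yl]-2,7,11-trimethyltrideca-2,4,6,8,10,12-hexaenal
Product: 28 (3S,5S,6S,3'R,6'R)-5,6-dihydro-β,ε-carotene-3,5,6,3'-tetrol, via phosphorus ylide 27 (not isolated)
Conditions: NaOMe (1.2 equiv), MeOH/CH2Cl2, 0 °C → rt; then heptane, 90 °C, under N2, dark
Reagents that add atoms: none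
Why: Wittig reaction, tolerant of the free hydroxyls under alkoxide conditions, should form C11=C12; thermal equilibration gives the all-E polyene and no stereocentre is touched.

**Compound list**

1 | methyl 2-(benzyloxy)acetate | COC(=O)COCc1ccccc1 | starting material
2 | 4,4-dimethoxybutan-2-one | CC(=O)CC(OC)OC | starting material
3 | lithium (Z)-2-(benzyloxy)-1-methoxyethen-1-olate | COC(=COCc1ccccc1)[O-].[Li+] | intermediate
4 | methyl 2-(benzyloxy)-3-hydroxy-5,5-dimethoxy-3-methylpentanoate (diastereomer mixture) | COC(=O)C(OCc1ccccc1)C(C)(O)CC(OC)OC | intermediate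
5 | 3-(benzyloxy)-6-methoxy-4-methyl-5,6-dihydro-2H-pyran-2-one (racemic) | COC1CC(C)=C(OCc2ccccc2)C(=O)O1 | intermediate
6 | 3-(benzyloxy)-4-methyl-2H-pyran-2-one | CC1=C(OCc2ccccc2)C(=O)OC=C1 | intermediate
7 | 2-methylpropene | CC(C)=C | starting material
8 | (1S,4S)-4-(benzyloxy)-5,8,8-trimethyl-2-oxabicyclo[2.2.2]oct-5-en-3-one | O=C2[C@]1(OCc3ccccc3)C(C)(C)C[C@H](O2)C=C1C | intermediate
9 | (1S,4S,5S)-4-(benzyloxy)-5-hydroxy-5,8,8-trimethyl-2-oxabicyclo[2.2.2]octan-3-one | O=C2[C@]1(OCc3ccccc3)C(C)(C)C[C@H](O2)C[C@]1(C)O | intermediate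
10 | (1S,4S,5S)-4,5-dihydroxy-5,8,8-trimethyl-2-oxabicyclo[2.2.2]octan-3-one | O=C2[C@]1(O)C(C)(C)C[C@H](O2)C[C@]1(C)O | intermediate
11 | (1S,4S,5S)-5,8,8-trimethyl-2-oxabicyclo[2.2.2]octane-3,4,5-triol (3-epimer mixture) | OC2[C@]1(O)C(C)(C)C[C@H](O2)C[C@]1(C)O | intermediate
12 | 1-(triphenylphosphoranylidene)propan-2-one | CC(=O)C=P(c1ccccc1)(c1ccccc1)c1ccccc1 | starting material
13 | (E)-4-[(1S,2S,4S)-1,2,4-trihydroxy-2,6,6-trimethylcyclohexyl]but-3-en-2-one | CC(=O)/C=C/[C@]1(O)C(C)(C)C[C@H](O)C[C@]1(C)O | intermediate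
14 | vinylmagnesium bromide | C=C[Mg]Br | starting material
15 | (1E)-3-methyl-1-[(1S,2S,4S)-1,2,4-trihydroxy-2,6,6-trimethylcyclohexyl]penta-1,4-dien-3-ol (3-epimer mixture) | C=CC(C)(O)/C=C/[C@]1(O)C(C)(C)C[C@H](O)C[C@]1(C)O | intermediate
16 | [(2E,4E)-3-methyl-5-[(1S,2S,4S)-1,2,4-trihydroxy-2,6,6-trimethylcyclohexyl]penta-2,4-dien-1-yl]triphenylphosphonium bromide | [Br-].c1ccccc1[P+](c1ccccc1)(c1ccccc1)C/C=C(C)/C=C/[C@]1(O)C(C)(C)C[C@H](O)C[C@]1(C)O | intermediate
17 | (R)-α-ionone, (E)-4-[(1R)-2,6,6-trimethylcyclohex-2-en-1-yl]but-3-en-2-one | CC1=CCCC(C)(C)[C@H]1/C=C/C(C)=O | starting material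
18 | 2-methyl-2-[(E)-2-[(1R)-2,6,6-trimethylcyclohex-2-en-1-yl]ethenyl]-1,3-dioxolane | CC1=CCCC(C)(C)[C@H]1/C=C/C2(C)OCCO2 | intermediate
19 | (4R)-3,5,5-trimethyl-4-[(E)-2-(2-methyl-1,3-dioxolan-2-yl)ethenyl]cyclohex-2-en-1-one | CC1=CC(=O)CC(C)(C)[C@H]1/C=C/C2(C)OCCO2 | intermediate
20 | (1R,4R)-3,5,5-trimethyl-4-[(E)-2-(2-methyl-1,3-dioxolan-2-yl)ethenyl]cyclohex-2-en-1-ol | CC1=C[C@H](O)CC(C)(C)[C@H]1/C=C/C2(C)OCCO2 | intermediate
21 | (E)-4-[(1R,4R)-4-hydroxy-2,6,6-trimethylcyclohex-2-en-1-yl]but-3-en-2-one | CC1=C[C@H](O)CC(C)(C)[C@H]1/C=C/C(C)=O | intermediate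
22 | (1R,4R)-4-[(1E)-3-hydroxy-3-methylpenta-1,4-dien-1-yl]-3,5,5-trimethylcyclohex-2-en-1-ol (side-chain epimer mixture) | CC1=C[C@H](O)CC(C)(C)[C@H]1/C=C/C(C)(O)C=C | intermediate
23 | [(2E,4E)-5-[(1R,4R)-4-hydroxy-2,6,6-trimethylcyclohex-2-en-1-yl]-3-methylpenta-2,4-dien-1-yl]triphenylphosphonium bromide | CC1=C[C@H](O)CC(C)(C)[C@H]1/C=C/C(C)=C/C[P+](c2ccccc2)(c2ccccc2)c2ccccc2.[Br-] | intermediate
24 | (2E,4E,6E)-2,7-dimethylocta-2,4,6-trienedial | O=C/C(C)=C/C=C/C=C(C)/C=O | starting material
25 | [(2E,4E)-5-[(1R,4R)-4-hydroxy-2,6,6-trimethylcyclohex-2-en-1-yl]-3-methylpenta-2,4-dien-1-ylidene]triphenylphosphorane | CC1=C[C@H](O)CC(C)(C)[C@H]1/C=C/C(C)=C/C=P(c2ccccc2)(c2ccccc2)c2ccccc2 | intermediate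
26 | (2E,4E,6E,8E,10E,12E)-13-[(1R,4R)-4-hydroxy-2,6,6-trimethylcyclohex-2-en-1-yl]-2,7,11-trimethyltrideca-2,4,6,8,10,12-hexaenal | CC1=C[C@H](O)CC(C)(C)[C@H]1/C=C/C(C)=C/C=C/C(C)=C/C=C/C=C(C)/C=O | intermediate
27 | [(2E,4E)-3-methyl-5-[(1S,2S,4S)-1,2,4-trihydroxy-2,6,6-trimethylcyclohexyl]penta-2,4-dien-1-ylidene]triphenylphosphorane | c1ccccc1P(c1ccccc1)(c1ccccc1)=C/C=C(C)/C=C/[C@]1(O)C(C)(C)C[C@H](O)C[C@]1(C)O | intermediate
28 | (3S,5S,6S,3'R,6'R)-5,6-dihydro-β,ε-carotene-3,5,6,3'-tetrol (CNP0219917.1) | CC1=C[C@H](O)CC(C)(C)[C@H]1/C=C/C(C)=C/C=C/C(C)=C/C=C/C=C(C)/C=C/C=C(C)/C=C/[C@]1(O)C(C)(C)C[C@H](O)C[C@]1(C)O | target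

**Step count**

Total: 17 steps. Longest linear sequence: 10 steps (steps 1–9 and 17).

**Steps most likely to fail**

Step 3. The chelated pyranone, which carries two donor substituents, may be too weak an acceptor, so that cationic oligomerisation of the alkene or ene-type proton loss outruns closure of the second bond; the facial discrimination by the ligand may also be low. The fallback sets out from 6 and 7 and gives up catalysis. An uncatalysed Diels–Alder reaction under high pressure (12–15 kbar, CH2Cl2, 40 °C), a known way to make 2-pyranones add unactivated alkenes with the CO2 bridge retained, should give racemic 4-(benzyloxy)-5,8,8-trimethyl-2-oxabicyclo[2.2.2]oct-5-en-3-one F1. Preparative chromatography on a chiral stationary phase then delivers the (1S,4S) enantiomer, and the route is rejoined at 8.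

Step 7. The free α,β-dihydroxy aldehyde that is in equilibrium with the lactol may undergo retro-aldol ring cleavage (the C5 hydroxyl is β to the aldehyde) or α-ketol ring expansion faster than the hindered neopentyl aldehyde is olefinated. The fallback sets out from 10 and masks both tertiary hydroxyls first. Silylation (Me3SiOTf, 2,6-lutidine, CH2Cl2, 0 °C) should give (1S,4S,5S)-5,8,8-trimethyl-4,5-bis(trimethylsilyloxy)-2-oxabicyclo[2.2.2]octan-3-one F2. Reduction (iBu2AlH, CH2Cl2, −78 °C) gives the lactol (1S,4S,5S)-5,8,8-trimethyl-4,5-bis(trimethylsilyloxy)-2-oxabicyclo[2.2.2]octan-3-ol F3, and Wittig reaction with 12 (toluene, 90 °C) gives (E)-4-[(1S,2S,4S)-4-hydroxy-2,6,6-trimethyl-1,2-bis(trimethylsilyloxy)cyclohexyl]but-3-en-2-one F4. Mild methanolysis (PPTS, MeOH, rt) removes the silyl groups, and the route is rejoined at 13.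

Step 4. Oxygen capture by the tertiary C5 radical may show poor facial selectivity, or the radical may be reduced to the alkane. The fallback sets out from 8 and replaces the radical hydration by an epoxide route. Epoxidation (mCPBA, NaHCO3, CH2Cl2, 0 °C) from the open lactone face should give the 5,6-epoxide of 8 with the oxirane oxygen syn to the lactone bridge F5. LiAlH4 (THF, 0 → 50 °C) reduces the lactone and opens the oxirane by hydride attack at its CH carbon, so the C5–O bond is kept, to give (1S,3S,4R)-4-(benzyloxy)-4-(hydroxymethyl)-3,5,5-trimethylcyclohexane-1,3-diol F6. Oxidative lactonisation of the primary alcohol onto the cis secondary hydroxyl (TEMPO cat., PhI(OAc)2, CH2Cl2, rt) then closes the bridge again, and the route is rejoined at 9.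

**Further compounds**

F1 | step 3 | racemic 4-(benzyloxy)-5,8,8-trimethyl-2-oxabicyclo[2.2.2]oct-5-en-3-one | O=C2C1(OCc3ccccc3)C(C)(C)CC(O2)C=C1C
F2 | step 7 | (1S,4S,5S)-5,8,8-trimethyl-4,5-bis(trimethylsilyloxy)-2-oxabicyclo[2.2.2]octan-3-one | O=C2[C@]1(O[Si](C)(C)C)C(C)(C)C[C@H](O2)C[C@]1(C)O[Si](C)(C)C
F3 | step 7 | (1S,4S,5S)-5,8,8-trimethyl-4,5-bis(trimethylsilyloxy)-2-oxabicyclo[2.2.2]octan-3-ol (3-epimer mixture) | OC2[C@]1(O[Si](C)(C)C)C(C)(C)C[C@H](O2)C[C@]1(C)O[Si](C)(C)C
F4 | step 7 | (E)-4-[(1S,2S,4S)-4-hydroxy-2,6,6-trimethyl-1,2-bis(trimethylsilyloxy)cyclohexyl]but-3-en-2-one | CC(=O)/C=C/[C@]1(O[Si](C)(C)C)C(C)(C)C[C@H](O)C[C@]1(C)O[Si](C)(C)C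
F5 | step 4 | 5,6-epoxide of 8, oxirane oxygen syn to the lactone bridge, (1S,4S,5S,6S)-4-(benzyloxy)-5,6-epoxy-5,8,8-trimethyl-2-oxabicyclo[2.2.2]octan-3-one | O=C2[C@]1(OCc3ccccc3)C(C)(C)C[C@H](O2)[C@@H]4O[C@]14C
F6 | step 4 | (1S,3S,4R)-4-(benzyloxy)-4-(hydroxymethyl)-3,5,5-trimethylcyclohexane-1,3-diol | OC[C@]1(OCc2ccccc2)C(C)(C)C[C@H](O)C[C@]1(C)O
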